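**Retrosynthetic overview**
The strategy rests on the ethano bridge C1(ring A)–CH2–CH2–C1'(ring B). C1 lies between the 4-hydroxybenzyl groups at C2 and C6, and C1' lies next to the one at C6', so a vinyl unit can accept one aryl group on each carbon.
Both aryl–bridge bonds are cut at once, giving a ring A aryllithium, vinylboronic acid pinacol ester and a ring B aryl triflate (three-component conjunctive coupling). The leftover C–B bond then becomes C–H, and five benzyl ethers are removed last.
The ring A bromide comes from 3-bromo-5-methoxyphenol by O-benzylation, diiodination of both positions flanking bromine, and a twofold iodide-selective Negishi benzylation. This avoids competing attack at the position between the two oxygens.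
The ring B triflate comes from 2,4,4'-trihydroxybenzophenone by benzylation of the two free hydroxyls, ionic hydrogenation of C=O and triflation of the formerly chelated hydroxyl.
No ring is formed in the route; all five target benzene rings come from the purchased building blocks.

Key step: step 8

Assumption: the target has no stereocentre. The boron-bearing carbon made in the key step is drawn (S) only for definiteness, since either ligand enantiomer serves and the centre is erased one step later.

**Step 1**
Reactants: 1 3-bromo-5-methoxyphenol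
Product: 2 1-(benzyloxy)-3-bromo-5-methoxybenzene
Conditions: BnBr (1.1 equiv), K2CO3, DMF, rt
Reagents that add atoms: benzyl bromide, BrCc1ccccc1
Why: Williamson ether synthesis, in which the phenoxide formed by K2CO3 displaces bromide from benzyl bromide by SN2 while the aryl bromide and the methyl ether are inert.

**Step 2**
Reactants: 2 1-(benzyloxy)-3-bromo-5-methoxybenzene
Product: 3 1-(benzyloxy)-3-bromo-2,4-diiodo-5-methoxybenzene
Conditions: NIS (2.1 equiv), TFA (0.3 equiv), MeCN, 0 °C to rt, dark
Reagents that add atoms: N-iodosuccinimide, O=C1CCC(=O)N1I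
Why: Electrophilic aromatic iodination should take the two positions next to bromine, as is usual for 5-substituted resorcinol diethers, because each is para to one alkoxy group and ortho to the other, whereas the third free position is shielded by the alkyl residues of both flanking alkoxy groups.

**Step 3**
Reactants: 4 4-(benzyloxy)benzyl chloride
Product: 5 [4-(benzyloxy)benzyl]zinc chloride (titrated THF solution, used as such)
Conditions: Zn dust (1.5 equiv), LiCl (1.5 equiv), THF, 25 °C
Reagents that add atoms: zinc, [Zn]
Why: Direct insertion of zinc into the activated benzylic carbon–chlorine bond, sped up and solubilised by LiCl, should run at room temperature with little Wurtz dimerisation and leaves the aryl benzyl ether untouched.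

**Step 4**
Reactants: 3 1-(benzyloxy)-3-bromo-2,4-diiodo-5-methoxybenzene; 5 [4-(benzyloxy)benzyl]zinc chloride (2.4 equiv)
Product: 6 1-(benzyloxy)-2,4-bis[4-(benzyloxy)benzyl]-3-bromo-5-methoxybenzene (ring A bromide)
Conditions: Pd(PPh3)4 (5 mol %), THF, 25 to 50 °C
Reagents that add atoms: none
Why: In this twofold Negishi coupling, zerovalent palladium bearing triphenylphosphine inserts into carbon–iodine bonds far faster than into carbon–bromine bonds, and the bromide becomes more shielded with each benzyl group installed beside it, so both iodides should be replaced and the bromide kept for step 8.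

**Step 5**
Reactants: 7 2,4,4'-trihydroxybenzophenone
Product: 8 [4-(benzyloxy)-2-hydroxyphenyl][4-(benzyloxy)phenyl]methanone
Conditions: BnBr (2.05 equiv), K2CO3 (2.2 equiv), acetone, reflux
Reagents that add atoms: benzyl bromide, BrCc1ccccc1
Why: Williamson ether synthesis under weak base, where the 2-hydroxyl is held in a hydrogen bond to the carbonyl oxygen and is much less nucleophilic, so two equivalents of benzyl bromide should alkylate only the 4- and 4'-hydroxyls.

**Step 6**
Reactants: 8 [4-(benzyloxy)-2-hydroxyphenyl][4-(benzyloxy)phenyl]methanone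
Product: 9 5-(benzyloxy)-2-[4-(benzyloxy)benzyl]phenol
Conditions: Et3SiH (3 equiv), TFA (10 equiv), CH2Cl2, 0 °C to rt
Reagents that add atoms: none
Why: In this Kursanov–Parnes ionic hydrogenation, the protonated ketone and the derived benzhydryl cation are both stabilised by para-alkoxy and ortho-hydroxy donors and each accepts hydride from the silane, while unsubstituted benzyl aryl ethers tolerate dilute TFA at or below room temperature.

**Step 7**
Reactants: 9 5-(benzyloxy)-2-[4-(benzyloxy)benzyl]phenol
Product: 10 5-(benzyloxy)-2-[4-(benzyloxy)benzyl]phenyl trifluoromethanesulfonate (ring B triflate)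
Conditions: Tf2O (1.2 equiv), pyridine (2 equiv), CH2Cl2, 0 °C
Reagents that add atoms: trifluoromethanesulfonic anhydride, O=S(=O)(OS(=O)(=O)C(F)(F)F)C(F)(F)F
Why: O-sulfonylation of the only free phenol, now released from chelation, is fast at 0 °C and the ethers and the diarylmethane are unaffected.

**Step 8**
Reactants: 6 1-(benzyloxy)-2,4-bis[4-(benzyloxy)benzyl]-3-bromo-5-methoxybenzene; 11 vinylboronic acid pinacol ester; 10 5-(benzyloxy)-2-[4-(benzyloxy)benzyl]phenyl trifluoromethanesulfonate
Product: 14 (S)-2-{1-[3-(benzyloxy)-2,6-bis(4-(benzyloxy)benzyl)-5-methoxyphenyl]-2-[5-(benzyloxy)-2-(4-(benzyloxy)benzyl)phenyl]ethyl}-4,4,5,5-tetramethyl-1,3,2-dioxaborolane, via ring A aryllithium 12 (not isolated), via lithium vinylboronate complex 13 (not isolated)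
Conditions: n-BuLi (1.0 equiv, titrated), THF, −78 °C; 11 (1.0 equiv), −78 °C to rt; volatiles removed in vacuo; then 10 (1.0 equiv), Pd(OAc)2 (3 mol %), MandyPhos ligand 1,1'-bis[bis(4-methoxy-3,5-dimethylphenyl)phosphino]-2,2'-bis[α-(dimethylamino)benzyl]ferrocene (single enantiomer, 3.6 mol %), KOTf (1 equiv, halide scavenger), THF, 60 °C
Reagents that add atoms: n-butyllithium, [Li]CCCC (supplies the lithium of 12 and 13)
Why: Bromine–lithium exchange at −78 °C should outrun proton transfer from the diarylmethane CH2 groups, and 12 is captured at once by the vacant orbital on boron of 11 to give the four-coordinate boronate 13; one equivalent of n-BuLi, followed by removal of 1-bromobutane with the solvent, leaves a halide-free medium, which matters because halide would occupy the palladium site that the alkene needs. Zerovalent palladium generated from Pd(OAc)2 and the bisphosphine inserts into the C–O bond of triflate 10 to give a cationic aryl complex of divalent palladium, which binds the vinyl group of 13 and so triggers migration of ring A from boron to the α-carbon, anti to the metal, while the terminal carbon becomes bound to palladium; reductive elimination then joins that carbon to C1' of ring B. The closest known reaction type is the palladium-catalysed conjunctive cross-coupling of aryllithium-derived vinylboron ate complexes with aryl triflates, and a migrating aryl group carrying two ortho benzyl groups exceeds the steric demand usually met in it, which is the main risk of the route. No ring is closed, and two skeletal bonds (C1–Cα and Cβ–C1') are formed. The one new stereocentre, Cα bearing boron, is set by the chiral ligand through the face of the vinyl group that binds palladium, but its configuration does not matter because step 9 turns it into a CH2 group. The metallate shift must win over Suzuki-type transfer of aryl or vinyl and over β-hydride elimination: the non-coordinating triflate keeps palladium cationic and alkene-seeking, the wide bite angle of the ferrocenyl ligand speeds reductive elimination, and crowded ring A is a poor group for transmetallation yet relieves strain at boron by migrating, which is why ring A serves as the nucleophile and the less hindered ring B as the electrophile.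

**Step 9**
Reactants: 14 benzylic pinacol boronate from step 8
Product: 15 1-(benzyloxy)-2,4-bis[4-(benzyloxy)benzyl]-3-{2-[5-(benzyloxy)-2-(4-(benzyloxy)benzyl)phenyl]ethyl}-5-methoxybenzene
Conditions: TBAF·3H2O (3 equiv), toluene/THF, 60 °C
Reagents that add atoms: none
Why: In this fluoride-promoted protodeboronation of a benzylic boronic ester, fluoride only activates boron as a four-coordinate boronate, whose C–B bond overlaps with the ring A π system and is protonated by the water of hydration, so the stereocentre becomes the second CH2 of the bridge and all ethers are inert.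

**Step 10**
Reactants: 15 pentabenzyl ether of the target
Product: 16 2,4-bis(4-hydroxybenzyl)-3-{2-[5-hydroxy-2-(4-hydroxybenzyl)phenyl]ethyl}-5-methoxyphenol (CNP0147493.0)
Conditions: H2 (1 atm), 10% Pd/C, THF/MeOH, rt
Reagents that add atoms: none
Why: Catalytic hydrogenolysis cleaves the five benzylic C–O bonds in one operation, while the diarylmethane and bibenzyl C–C bonds and the methyl ether are not attacked under these conditions.

**Compound list**
1 | 3-bromo-5-methoxyphenol | COc1cc(O)cc(Br)c1 | starting material
2 | 1-(benzyloxy)-3-bromo-5-methoxybenzene | COc1cc(Br)cc(OCc2ccccc2)c1 | intermediate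
3 | 1-(benzyloxy)-3-bromo-2,4-diiodo-5-methoxybenzene | COc1cc(OCc2ccccc2)c(I)c(Br)c1I | intermediate
4 | 4-(benzyloxy)benzyl chloride | ClCc1ccc(OCc2ccccc2)cc1 | starting material
5 | [4-(benzyloxy)benzyl]zinc chloride | Cl[Zn]Cc1ccc(OCc2ccccc2)cc1 | intermediate
6 | 1-(benzyloxy)-2,4-bis[4-(benzyloxy)benzyl]-3-bromo-5-methoxybenzene | COc1cc(OCc2ccccc2)c(Cc2ccc(OCc3ccccc3)cc2)c(Br)c1Cc1ccc(OCc2ccccc2)cc1 | intermediate
7 | 2,4,4'-trihydroxybenzophenone | O=C(c1ccc(O)cc1)c1ccc(O)cc1O | starting material
8 | [4-(benzyloxy)-2-hydroxyphenyl][4-(benzyloxy)phenyl]methanone | O=C(c1ccc(OCc2ccccc2)cc1)c1ccc(OCc2ccccc2)cc1O | intermediate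
9 | 5-(benzyloxy)-2-[4-(benzyloxy)benzyl]phenol | Oc1cc(OCc2ccccc2)ccc1Cc1ccc(OCc2ccccc2)cc1 | intermediate
10 | 5-(benzyloxy)-2-[4-(benzyloxy)benzyl]phenyl trifluoromethanesulfonate | O=S(=O)(Oc1cc(OCc2ccccc2)ccc1Cc1ccc(OCc2ccccc2)cc1)C(F)(F)F | intermediate
11 | vinylboronic acid pinacol ester | C=CB1OC(C)(C)C(C)(C)O1 | starting material
12 | {3-(benzyloxy)-2,6-bis[4-(benzyloxy)benzyl]-5-methoxyphenyl}lithium | [Li]c1c(Cc2ccc(OCc3ccccc3)cc2)c(OCc2ccccc2)cc(OC)c1Cc1ccc(OCc2ccccc2)cc1 | intermediate
13 | lithium {3-(benzyloxy)-2,6-bis[4-(benzyloxy)benzyl]-5-methoxyphenyl}(pinacolato)(vinyl)borate | [Li+].C=C[B-]1(OC(C)(C)C(C)(C)O1)c1c(Cc2ccc(OCc3ccccc3)cc2)c(OCc2ccccc2)cc(OC)c1Cc1ccc(OCc2ccccc2)cc1 | intermediate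
14 | (S)-2-{1-[3-(benzyloxy)-2,6-bis(4-(benzyloxy)benzyl)-5-methoxyphenyl]-2-[5-(benzyloxy)-2-(4-(benzyloxy)benzyl)phenyl]ethyl}-4,4,5,5-tetramethyl-1,3,2-dioxaborolane | COc1cc(OCc2ccccc2)c(Cc2ccc(OCc3ccccc3)cc2)c([C@H](Cc2cc(OCc3ccccc3)ccc2Cc2ccc(OCc3ccccc3)cc2)B2OC(C)(C)C(C)(C)O2)c1Cc1ccc(OCc2ccccc2)cc1 | intermediate
15 | 1-(benzyloxy)-2,4-bis[4-(benzyloxy)benzyl]-3-{2-[5-(benzyloxy)-2-(4-(benzyloxy)benzyl)phenyl]ethyl}-5-methoxybenzene | COc1cc(OCc2ccccc2)c(Cc2ccc(OCc3ccccc3)cc2)c(CCc2cc(OCc3ccccc3)ccc2Cc2ccc(OCc3ccccc3)cc2)c1Cc1ccc(OCc2ccccc2)cc1 | intermediate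
16 | 2,4-bis(4-hydroxybenzyl)-3-{2-[5-hydroxy-2-(4-hydroxybenzyl)phenyl]ethyl}-5-methoxyphenol | COc1cc(O)c(Cc2ccc(O)cc2)c(CCc2cc(O)ccc2Cc2ccc(O)cc2)c1Cc1ccc(O)cc1 | target

**Step count**
Total step count: 10.
Longest linear sequence: 6 steps (1, 2, 4, 8, 9, 10 from compound 1; equally 5, 6, 7, 8, 9, 10 from compound 7).

**Steps most likely to fail**

Step 8. Migration of the doubly ortho-substituted aryl group may be too slow. In that case direct transfer of aryl or vinyl to palladium, β-hydride elimination, or protonation of the aryllithium by a diarylmethane CH2 could take over. The fallback makes the two bridge bonds one after the other by known chemistry and sets out from 6.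
- Bromine–lithium exchange as in step 8, then quenching of 12 with DMF at −78 °C, should give 3-(benzyloxy)-2,6-bis[4-(benzyloxy)benzyl]-5-methoxybenzaldehyde F1.
- Wittig methylenation (Ph3PCH3Br, KOt-Bu, THF) should give 1-(benzyloxy)-2,4-bis[4-(benzyloxy)benzyl]-5-methoxy-3-vinylbenzene F2.
- Anti-Markovnikov hydroboration with 9-BBN-H in THF should give 9-{2-[3-(benzyloxy)-2,6-bis(4-(benzyloxy)benzyl)-5-methoxyphenyl]ethyl}-9-borabicyclo[3.3.1]nonane F3.
- F3 is coupled in the same flask with triflate 10 by B-alkyl Suzuki–Miyaura coupling (PdCl2(dppf), aqueous K3PO4, THF/DMF, 60 °C). The crowded ring is now two carbons away from the metal.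
- The fallback comes back to the route at 15, so step 9 is no longer needed.

Step 9. Protonolysis of the C–B bond may be sluggish, because the boronate is secondary and crowded and the developing benzylic carbanion is only modestly stabilised. The fallback sets out from 14 and replaces protonolysis by oxidation, elimination and reduction.
- Oxidation with retention (NaBO3·4H2O, THF/H2O, rt) should give (S)-1-[3-(benzyloxy)-2,6-bis(4-(benzyloxy)benzyl)-5-methoxyphenyl]-2-[5-(benzyloxy)-2-(4-(benzyloxy)benzyl)phenyl]ethanol F4.
- Neutral syn-elimination with the Burgess reagent (toluene, 60 °C) avoids a free benzylic cation, which could cyclise onto a neighbouring benzyl ring. It should give (E)-1-(benzyloxy)-2,4-bis[4-(benzyloxy)benzyl]-3-{2-[5-(benzyloxy)-2-(4-(benzyloxy)benzyl)phenyl]vinyl}-5-methoxybenzene F5. The alkene geometry is of no consequence.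
- The conditions of step 10 (H2, 10% Pd/C) then saturate the alkene and cleave the five benzyl ethers together.
- The fallback comes back to the route at 16.

Step 4. Oxidative addition at the doubly ortho-substituted iodides may stall after the first coupling. Discrimination between iodide and bromide may erode on heating, and the benzylzinc reagent may homocouple. The fallback sets out from 3 and uses polar chemistry without palladium.
- Iodine–magnesium exchange (i-PrMgCl·LiCl, THF, −40 °C) is run cold enough that the ortho-bromoarylmagnesium does not eliminate to an aryne.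
- Addition to 4-(benzyloxy)benzaldehyde (O=Cc1ccc(OCc2ccccc2)cc1) should give either or both of two racemic mono-adducts: [6-(benzyloxy)-2-bromo-3-iodo-4-methoxyphenyl][4-(benzyloxy)phenyl]methanol F6 and [4-(benzyloxy)-2-bromo-3-iodo-6-methoxyphenyl][4-(benzyloxy)phenyl]methanol F7.
- A second exchange–addition cycle converges both mono-adducts on [4-(benzyloxy)-2-bromo-6-methoxy-1,3-phenylene]bis{[4-(benzyloxy)phenyl]methanol} F8, a mixture of diastereomers.
- Ionic reduction of both benzhydrols (Et3SiH, TFA, CH2Cl2, 0 °C) erases the carbinol centres.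
- The fallback comes back to the route at 6.

**Further compounds**
F1 | step 8 | 3-(benzyloxy)-2,6-bis[4-(benzyloxy)benzyl]-5-methoxybenzaldehyde | COc1cc(OCc2ccccc2)c(Cc2ccc(OCc3ccccc3)cc2)c(C=O)c1Cc1ccc(OCc2ccccc2)cc1
F2 | step 8 | 1-(benzyloxy)-2,4-bis[4-(benzyloxy)benzyl]-5-methoxy-3-vinylbenzene | COc1cc(OCc2ccccc2)c(Cc2ccc(OCc3ccccc3)cc2)c(C=C)c1Cc1ccc(OCc2ccccc2)cc1
F3 | step 8 | 9-{2-[3-(benzyloxy)-2,6-bis(4-(benzyloxy)benzyl)-5-methoxyphenyl]ethyl}-9-borabicyclo[3.3.1]nonane | COc1cc(OCc2ccccc2)c(Cc2ccc(OCc3ccccc3)cc2)c(CCB2C3CCCC2CCC3)c1Cc1ccc(OCc2ccccc2)cc1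
F4 | step 9 | (S)-1-[3-(benzyloxy)-2,6-bis(4-(benzyloxy)benzyl)-5-methoxyphenyl]-2-[5-(benzyloxy)-2-(4-(benzyloxy)benzyl)phenyl]ethanol | COc1cc(OCc2ccccc2)c(Cc2ccc(OCc3ccccc3)cc2)c([C@H](Cc2cc(OCc3ccccc3)ccc2Cc2ccc(OCc3ccccc3)cc2)O)c1Cc1ccc(OCc2ccccc2)cc1
F5 | step 9 | (E)-1-(benzyloxy)-2,4-bis[4-(benzyloxy)benzyl]-3-{2-[5-(benzyloxy)-2-(4-(benzyloxy)benzyl)phenyl]vinyl}-5-methoxybenzene | COc1cc(OCc2ccccc2)c(Cc2ccc(OCc3ccccc3)cc2)c(/C=C/c2cc(OCc3ccccc3)ccc2Cc2ccc(OCc3ccccc3)cc2)c1Cc1ccc(OCc2ccccc2)cc1
F6 | step 4 | [6-(benzyloxy)-2-bromo-3-iodo-4-methoxyphenyl][4-(benzyloxy)phenyl]methanol (racemic) | COc1cc(OCc2ccccc2)c(C(O)c2ccc(OCc3ccccc3)cc2)c(Br)c1I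
F7 | step 4 | [4-(benzyloxy)-2-bromo-3-iodo-6-methoxyphenyl][4-(benzyloxy)phenyl]methanol (racemic) | COc1cc(OCc2ccccc2)c(I)c(Br)c1C(O)c1ccc(OCc2ccccc2)cc1
F8 | step 4 | [4-(benzyloxy)-2-bromo-6-methoxy-1,3-phenylene]bis{[4-(benzyloxy)phenyl]methanol} (mixture of diastereomers) | COc1cc(OCc2ccccc2)c(C(O)c2ccc(OCc3ccccc3)cc2)c(Br)c1C(O)c1ccc(OCc2ccccc2)cc1
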